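The earlier runs and the new flask were generated by integration for an exercise, and the scatter is random.

In a closed flask of constant volume, the starting material charged always equals what is left plus what has been used, so the amount used, in moles per litre, is the charge times the fraction lost.

| flask | starting material | reagent | transfer agent | initiator | remark | time |
|---|---|---|---|---|---|---|
| north-west | 0.25 M | 1.5 M | 0.50 M | 12 mM | run made earlier |  |
| west | 0.38 M | 1.5 M | 0.50 M | 12 mM | run made earlier |  |
| flask | 0.50 M | 1.50 M | 0.500 M | 12 mM |  | 40 h |

| run | time / h | over-reaction product / % | target / % | starting material / % | side product / % | first chain carrier / % |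
|---|---|---|---|---|---|---|
| north-west | 2.50 | 0 | 0.6 | 98.8 | 0 | 0 |
| north-west | 6.00 | 0.2 | 1.5 | 98.3 | 1.3 | 0 |
| north-west | 15.0 | 1.8 | 1.8 | 95.8 | 0.7 | 0 |
| north-west | 30.0 | 3.0 | 3.3 | 91.2 | 2.0 | 0.5 |
| west | 8.00 | 1.2 | 0.9 | 99.1 | 0.1 | 0 |
| west | 15.0 | 1.5 | 0.5 | 96.5 | 0 | 0.7 |
| west | 25.0 | 1.6 | 1.6 | 94.4 | 1.7 | 0.2 |
| west | 30.0 | 3.3 | 1.3 | 93.6 | 2.1 | 0 |

(standard deviation of a reading: 0.5 percentage points)

- in percentages every species weighs as the starting material in it: one ended chains B counts as two
- on the list of suspects stand: initiator -> 2 initiating radical; starting material + initiating radical -> capped initiator + first chain carrier; reagent + first chain carrier -> target + second chain carrier; starting material + second chain carrier -> by-product + first chain carrier; transfer agent + first chain carrier -> side product + idle radical; 2 idle radical -> ended radicals; 2 second chain carrier -> ended chains A; 2 first chain carrier -> ended chains B; target -> over-reaction product; starting material -> decomposition product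

- where most of what was charged as starting material, at 40 h is found (target / over-reaction product / side product / first chain carrier / starting material)
- the largest share itself, whichever of these holds it, in percent of the starting material charged

The two runs seem to contradict each other. After 30.0 h the readings put the loss of starting material in the north-west run, charged with 0.25 M, at 8.80%, but in the west run, charged with more, 0.38 M, at less, 6.40%. A first-order loss with one rate constant takes the same percentage at any charge.

The balance clears this up. In moles per litre, these readings give, on average over the run, 7.33 × 10⁻⁴ M h⁻¹ for the north-west run and 8.11 × 10⁻⁴ M h⁻¹ for the west run. With a scatter of 0.5 percentage points on each reading, these are close enough to average. We call their mean, 7.72 × 10⁻⁴ M h⁻¹, the absolute loss rate: the amount of starting material used per litre each hour at these charges. This is apparent zero-order behaviour. By our own reckoning, 40 h at this rate uses 0.0309 M in the flask charged with 0.50 M, which leaves 93.8% of the starting material.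

The forecast names starting material at 93%, a little below our figure, on the ground that “The absolute rate is therefore almost independent of starting-material concentration”.

The flask gives starting material at 94.0%.

    initiator → 2 initiating radical (k = 2.80 × 10⁻⁶ s⁻¹)
    starting material + initiating radical → capped initiator + first chain carrier (k = 20000 L mol⁻¹ s⁻¹)
    reagent + first chain carrier → target + second chain carrier (k = 750 L mol⁻¹ s⁻¹)
    starting material + second chain carrier → by-product + first chain carrier (k = 12000 L mol⁻¹ s⁻¹)
    transfer agent + first chain carrier → side product + idle radical (kL = 870 L mol⁻¹ s⁻¹)
    2 idle radical → ended radicals (k = 1.00 × 10⁶ L mol⁻¹ s⁻¹)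
    2 second chain carrier → ended chains A (k = 6.00 × 10⁶ L mol⁻¹ s⁻¹)
    2 first chain carrier → ended chains B (k = 4.00 × 10⁸ L mol⁻¹ s⁻¹)
    target → over-reaction product (k = 2.40 × 10⁻⁵ s⁻¹)
    starting material → decomposition product (k = 1.70 × 10⁻⁸ s⁻¹)

The flask has used on average 7.44 × 10⁻⁴ M h⁻¹ of starting material, against the loss rate of 7.72 × 10⁻⁴ M h⁻¹ read from the runs, and at 18.0 h the reaction of starting material with the second chain carrier uses it 2.6 times as fast as its reaction with the initiating radical, yet that faster step gives starting material a half-life of 27 d, long against the 40 h of this flask. For the neighbouring flask charged with 2.0 M of starting material, all else as in this flask, the same loss rate gives 98.5% left, and that neighbouring flask holds 98.3%.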